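The pyran ring is opened at O1–C8a. In sargachromanol C the ring oxygen O1 is bonded to C8a, which stands para to the C6 hydroxyl and between C4a and the methyl-bearing C8. Read backwards, the benzene ring is a 3,5-dialkylated phenol in which the side-chain tertiary oxygen takes the place of the para hydrogen. Oxidising that phenol with PhI(OAc)2 and methanol should forge O1–C8a and close the pyran ring in one operation, giving an 8a-methoxy quinone monoketal that mild reduction re-aromatises. The precursor is an open-chain phenol carrying both stereocentres: the (3R)-tertiary carbinol from Sharpless epoxidation of farnesol, the (12R)-allylic carbinol from reagent-controlled allylboration.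

Key step: step 10

Remark: ring atoms carry chroman numbers (O1, C2 … C8a); the chromanol passed through in step 10 is the target itself, so it bears the number 14, ahead of the ketal 15.
Remark: (+)-Ipc2B(allyl) means the B-allyldiisopinocampheylborane built from (−)-α-pinene, assumed purchasable as a pentane solution.

Step 1
Reactants: 1 3-bromo-5-methylphenol
Product: 2 (3-bromo-5-methylphenoxy)(tert-butyl)dimethylsilane
Conditions: TBSCl, imidazole, DMF, rt
Reagents that add atoms: tert-butyl(chloro)dimethylsilane (TBSCl), CC(C)(C)[Si](C)(C)Cl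
Why: Silylation of a phenol with a silyl chloride and imidazole masks the acidic O–H so that the aryl bromide can later be turned into a Grignard reagent.

Step 2
Reactants: 3 (2E,6E)-farnesol
Product: 4 [(2R,3R)-3-[(3E)-4,8-dimethylnona-3,7-dien-1-yl]-3-methyloxiran-2-yl]methanol
Conditions: Ti(OiPr)4 (5 mol%), D-(−)-diethyl tartrate (7.5 mol%), t-BuOOH (decane), 4 Å molecular sieves, CH2Cl2, −20 °C
Reagents that add atoms: tert-butyl hydroperoxide, CC(C)(C)OO
Why: Sharpless asymmetric epoxidation reacts only at the alkene of the allylic alcohol, and with the D-(−)-tartrate (the L-(+)-ester gives the 2S,3S series from E-allylic alcohols such as geraniol) the oxygen should be delivered to the face that gives the (2R,3R)-epoxide, which sets the centre that becomes C2 of the chroman.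

Step 3
Reactants: 4 [(2R,3R)-3-[(3E)-4,8-dimethylnona-3,7-dien-1-yl]-3-methyloxiran-2-yl]methanol
Product: 5 (3R,6E)-3,7,11-trimethyldodeca-6,10-diene-1,3-diol
Conditions: NaAlH2(OCH2CH2OMe)2, THF, 0 °C → rt; aq. potassium sodium tartrate
Reagents that add atoms: none
Why: Hydroxyl-directed reductive opening of a 2,3-epoxy alcohol: the alkoxyaluminate at C1 delivers hydride to C2, the less substituted epoxide carbon, so the C3–O bond is not broken and the tertiary carbinol keeps its R configuration.

Step 4
Reactants: 5 (3R,6E)-3,7,11-trimethyldodeca-6,10-diene-1,3-diol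
Product: 6 (3R,6E)-3-hydroxy-3,7,11-trimethyldodeca-6,10-dien-1-yl 4-methylbenzenesulfonate
Conditions: TsCl (1.1 equiv), Et3N, DMAP (cat.), CH2Cl2, 0 °C
Reagents that add atoms: 4-methylbenzenesulfonyl chloride (TsCl), Cc1ccc(cc1)S(=O)(=O)Cl
Why: Selective sulfonylation: the primary hydroxyl reacts far faster than the hindered tertiary one, which stays free.

Step 5
Reactants: 6 (3R,6E)-3-hydroxy-3,7,11-trimethyldodeca-6,10-dien-1-yl 4-methylbenzenesulfonate; 2 (3-bromo-5-methylphenoxy)(tert-butyl)dimethylsilane
Product: 8 (3R,6E)-1-[3-[tert-butyl(dimethyl)silyl]oxy-5-methylphenyl]-3,7,11-trimethyldodeca-6,10-dien-3-ol, via aryl Grignard reagent 7 (not isolated)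
Conditions: 2 (2.5 equiv), Mg, I2 (cat.), THF, 50 °C; then 6, Li2CuCl4 (5 mol%), THF, −78 → 0 °C; aq. NH4Cl
Reagents that add atoms: none
Why: Copper-catalysed coupling of a Grignard reagent with a primary alkyl tosylate (Kochi–Schlosser type) forms the aryl–CH2 bond at C1; the first equivalent of 7 only deprotonates the tertiary hydroxyl, whose magnesium alkoxide is a poor nucleophile below 0 °C, and the C3 centre is not involved.

Step 6
Reactants: 8 (3R,6E)-1-[3-[tert-butyl(dimethyl)silyl]oxy-5-methylphenyl]-3,7,11-trimethyldodeca-6,10-dien-3-ol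
Product: 10 (2E,6E,10R)-12-[3-[tert-butyl(dimethyl)silyl]oxy-5-methylphenyl]-10-hydroxy-2,6,10-trimethyldodeca-2,6-dienal, via allylic alcohol 9 (not isolated)
Conditions: SeO2 (0.3 equiv), t-BuOOH, salicylic acid (cat.), CH2Cl2, 0 °C → rt; crude, then MnO2, CH2Cl2, rt
Reagents that add atoms: tert-butyl hydroperoxide, CC(C)(C)OO; selenium dioxide, O=[Se]=O (catalytic carrier of the oxygen atom)
Why: Selenium dioxide allylic oxidation (ene reaction, then [2,3]-sigmatropic shift) should select the (E)-methyl group of the terminal, most accessible trisubstituted alkene, and MnO2, which oxidises only the allylic alcohol, converges the alcohol/aldehyde mixture on the (E)-enal.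

Step 7
Reactants: 10 (2E,6E,10R)-12-[3-[tert-butyl(dimethyl)silyl]oxy-5-methylphenyl]-10-hydroxy-2,6,10-trimethyldodeca-2,6-dienal
Product: 11 (4R,5E,9E,13R)-15-[3-[tert-butyl(dimethyl)silyl]oxy-5-methylphenyl]-5,9,13-trimethylpentadeca-1,5,9-triene-4,13-diol
Conditions: (+)-Ipc2B(allyl) (2.2 equiv, pentane), Et2O, −78 °C; then NaBO3·4H2O, THF/H2O, rt
Reagents that add atoms: (+)-B-allyldiisopinocampheylborane, C=CCB([C@H]1C[C@H]2C[C@@H]([C@@H]1C)C2(C)C)[C@H]1C[C@H]2C[C@@H]([C@@H]1C)C2(C)C
Why: Brown allylboration through a closed six-membered transition state: the isopinocampheyl groups of the reagent from (−)-α-pinene should direct allyl transfer to the re face of the enal, giving the (4R)-carbinol under reagent control (the remote C13 centre has no say), and allyl transfer avoids the γ-selective, reverse-prenyl addition usual for prenyl metal reagents.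

Step 8
Reactants: 11 (4R,5E,9E,13R)-15-[3-[tert-butyl(dimethyl)silyl]oxy-5-methylphenyl]-5,9,13-trimethylpentadeca-1,5,9-triene-4,13-diol
Product: 12 (3R,6E,10E,12R)-1-[3-[tert-butyl(dimethyl)silyl]oxy-5-methylphenyl]-3,7,11,15-tetramethylhexadeca-6,10,14-triene-3,12-diol
Conditions: 2-methyl-2-butene/CH2Cl2 (1:1), second-generation Grubbs catalyst RuCl2(=CHPh)(PCy3)(H2IMes) (5 mol%), rt
Reagents that add atoms: 2-methyl-2-butene, CC=C(C)C
Why: Olefin cross-metathesis of the monosubstituted alkene with excess 2-methyl-2-butene exchanges the terminal CH2 for an isopropylidene group and releases propene, the trisubstituted alkenes of 11 being far slower partners for the ruthenium carbene, so the allyl group should become the prenyl group without touching either stereocentre.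

Step 9
Reactants: 12 (3R,6E,10E,12R)-1-[3-[tert-butyl(dimethyl)silyl]oxy-5-methylphenyl]-3,7,11,15-tetramethylhexadeca-6,10,14-triene-3,12-diol
Product: 13 3-[(3R,6E,10E,12R)-3,12-dihydroxy-3,7,11,15-tetramethylhexadeca-6,10,14-trien-1-yl]-5-methylphenol
Conditions: Bu4NF (1.1 equiv), THF, 0 °C; aq. NH4Cl
Reagents that add atoms: none
Why: Fluoride-induced cleavage of the aryl silyl ether (strong Si–F bond, phenoxide as leaving group) should free the phenol within minutes while both alcohols, which need no protection for the next step, and the alkenes stay untouched.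

Step 10
Reactants: 13 3-[(3R,6E,10E,12R)-3,12-dihydroxy-3,7,11,15-tetramethylhexadeca-6,10,14-trien-1-yl]-5-methylphenol
Product: 15 (2R)-2-[(3E,7E,9R)-9-hydroxy-4,8,12-trimethyltrideca-3,7,11-trien-1-yl]-8a-methoxy-2,8-dimethyl-3,4-dihydro-2H-chromen-6(8aH)-one (both C8a epimers), via chromanol 14 (not isolated)
Conditions: PhI(OAc)2 (2.2 equiv, two portions), MeOH (30 equiv), MeCN (0.01 M), 0 °C; aq. NaHCO3
Reagents that add atoms: methanol, CO
Why: Proposed new method: ligand exchange on trivalent iodine gives an aryloxy iodane, and departure of PhI leaves a phenoxenium-type cation whose para carbon, the future C8a, is attacked by the tethered tertiary hydroxyl; tautomerisation gives chromanol 14, which as a 4-alkoxyphenol is oxidised faster than 13 by the second equivalent, and methanol then adds to the O1-stabilised C8a cation to give the mixed ketal 15 (methanol adding before the hydroxyl would only reverse the order of the two C–O bond formations). The closest known reactions are the PhI(OAc)2/methanol oxidation of para-unsubstituted phenols to 4,4-dialkoxycyclohexadienones, the spiroetherification of para-(hydroxyalkyl)phenols with the same reagent and the oxidation of tocopherol-type chromanols to 8a-alkoxy chromenones, whereas closure of a fused pyran ring from a meta-(3-hydroxyalkyl)phenol has not been shown. The pyran ring (O1, C2, C3, C4, C4a, C8a) closes by C–O bond formation, the oxygen attacking a ring carbon of the cation next to the tether-bearing C4a, a 6-endo-trig closure with respect to the C4a–C8a bond. C8a becomes a stereocentre without control, so both epimers are expected, which is harmless because the centre is flattened again in step 11, and C2 and the side-chain carbinol are not touched. The step needs para (C8a) and not ortho (C5, C7) capture and oxidation of the phenol alone: phenoxenium capture is intrinsically para-selective, the oxygen on C8a localises the charge there in the second oxidation, methanol is held to about thirty equivalents in acetonitrile so that solvent does not out-compete the tethered hydroxyl, and PhI(OAc)2 at 0 °C does not attack trisubstituted alkenes or unactivated alcohols on this time scale.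

Step 11
Reactants: 15 (2R)-2-[(3E,7E,9R)-9-hydroxy-4,8,12-trimethyltrideca-3,7,11-trien-1-yl]-8a-methoxy-2,8-dimethyl-3,4-dihydro-2H-chromen-6(8aH)-one
Product: 14 sargachromanol C, (2R)-2-[(3E,7E,9R)-9-hydroxy-4,8,12-trimethyltrideca-3,7,11-trien-1-yl]-2,8-dimethyl-3,4-dihydro-2H-chromen-6-ol
Conditions: L-ascorbic acid (5 equiv), AcOH (5 equiv), MeOH, rt, argon
Reagents that add atoms: none
Why: Reduction of an 8a-alkoxy chromen-6-one of the tocopherone type by ascorbic acid is established chemistry: acid-assisted loss of the exocyclic methoxy group gives a cation stabilised by O1 that takes up two electrons and a proton, so the benzene ring is restored, both C8a epimers converge, and neither O1–C8a nor O1–C2 is broken.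

Compound list
1 | 3-bromo-5-methylphenol | Cc1cc(O)cc(Br)c1 | starting material
2 | (3-bromo-5-methylphenoxy)(tert-butyl)dimethylsilane | Cc1cc(O[Si](C)(C)C(C)(C)C)cc(Br)c1 | intermediate
3 | (2E,6E)-farnesol | CC(C)=CCC/C(C)=C/CC/C(C)=C/CO | starting material
4 | [(2R,3R)-3-[(3E)-4,8-dimethylnona-3,7-dien-1-yl]-3-methyloxiran-2-yl]methanol | CC(C)=CCC/C(C)=C/CC[C@@]1(C)O[C@@H]1CO | intermediate
5 | (3R,6E)-3,7,11-trimethyldodeca-6,10-diene-1,3-diol | CC(C)=CCC/C(C)=C/CC[C@@](CCO)(C)O | intermediate
6 | (3R,6E)-3-hydroxy-3,7,11-trimethyldodeca-6,10-dien-1-yl 4-methylbenzenesulfonate | CC(C)=CCC/C(C)=C/CC[C@@](CCOS(=O)(=O)c1ccc(C)cc1)(C)O | intermediate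
7 | [3-[tert-butyl(dimethyl)silyl]oxy-5-methylphenyl]magnesium bromide | Cc1cc(O[Si](C)(C)C(C)(C)C)cc([Mg]Br)c1 | intermediate (not isolated)
8 | (3R,6E)-1-[3-[tert-butyl(dimethyl)silyl]oxy-5-methylphenyl]-3,7,11-trimethyldodeca-6,10-dien-3-ol | CC(C)=CCC/C(C)=C/CC[C@@](CCc1cc(C)cc(O[Si](C)(C)C(C)(C)C)c1)(C)O | intermediate
9 | (2E,6E,10R)-12-[3-[tert-butyl(dimethyl)silyl]oxy-5-methylphenyl]-2,6,10-trimethyldodeca-2,6-diene-1,10-diol | OC/C(C)=C/CC/C(C)=C/CC[C@@](CCc1cc(C)cc(O[Si](C)(C)C(C)(C)C)c1)(C)O | intermediate (not isolated)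
10 | (2E,6E,10R)-12-[3-[tert-butyl(dimethyl)silyl]oxy-5-methylphenyl]-10-hydroxy-2,6,10-trimethyldodeca-2,6-dienal | O=C/C(C)=C/CC/C(C)=C/CC[C@@](CCc1cc(C)cc(O[Si](C)(C)C(C)(C)C)c1)(C)O | intermediate
11 | (4R,5E,9E,13R)-15-[3-[tert-butyl(dimethyl)silyl]oxy-5-methylphenyl]-5,9,13-trimethylpentadeca-1,5,9-triene-4,13-diol | C=CC[C@@H](O)/C(C)=C/CC/C(C)=C/CC[C@@](CCc1cc(C)cc(O[Si](C)(C)C(C)(C)C)c1)(C)O | intermediate
12 | (3R,6E,10E,12R)-1-[3-[tert-butyl(dimethyl)silyl]oxy-5-methylphenyl]-3,7,11,15-tetramethylhexadeca-6,10,14-triene-3,12-diol | CC(C)=CC[C@@H](O)/C(C)=C/CC/C(C)=C/CC[C@@](CCc1cc(C)cc(O[Si](C)(C)C(C)(C)C)c1)(C)O | intermediate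
13 | 3-[(3R,6E,10E,12R)-3,12-dihydroxy-3,7,11,15-tetramethylhexadeca-6,10,14-trien-1-yl]-5-methylphenol | CC(C)=CC[C@@H](O)/C(C)=C/CC/C(C)=C/CC[C@@](CCc1cc(C)cc(O)c1)(C)O | intermediate (precursor of the key step)
14 | sargachromanol C, (2R)-2-[(3E,7E,9R)-9-hydroxy-4,8,12-trimethyltrideca-3,7,11-trien-1-yl]-2,8-dimethyl-3,4-dihydro-2H-chromen-6-ol | CC(C)=CC[C@@H](O)/C(C)=C/CC/C(C)=C/CC[C@]1(C)CCc2cc(O)cc(C)c2O1 | target (also passed through, not isolated, in step 10)
15 | (2R)-2-[(3E,7E,9R)-9-hydroxy-4,8,12-trimethyltrideca-3,7,11-trien-1-yl]-8a-methoxy-2,8-dimethyl-3,4-dihydro-2H-chromen-6(8aH)-one, both C8a epimers | CC(C)=CC[C@@H](O)/C(C)=C/CC/C(C)=C/CC[C@]1(C)CCC2=CC(=O)C=C(C)C2(OC)O1 | intermediate (product of the key step)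

Total step count: 11. Longest linear sequence: 10 steps (steps 2 to 11, from farnesol); step 1 prepares the aryl partner that enters in step 5.

Steps most likely to fail

Step 10. The cation may be captured at an ortho carbon, two molecules of methanol may add in place of the tethered hydroxyl, or two phenol units may couple oxidatively. The fallback uses known chemistry and sets out from 13. Oxidation with (KSO3)2NO in buffered aqueous acetone (Teuber oxidation of a para-unsubstituted phenol) installs the para oxygen and should give the hydroxyalkyl quinone 2-[(3R,6E,10E,12R)-3,12-dihydroxy-3,7,11,15-tetramethylhexadeca-6,10,14-trien-1-yl]-6-methylcyclohexa-2,5-diene-1,4-dione F1. Its tertiary hydroxyl adds to the neighbouring C1 carbonyl, and trimethyl orthoformate, methanol and catalytic TsOH fix this cyclic hemiketal as the methyl ketal, as is done when hydroxyalkyl quinones of the tocopherol series are returned to chromanols. That ketal is 15, so the route is rejoined at 15 before step 11. O1–C8a then comes from carbonyl addition in place of C–H oxidation, and the C2–O bond is again never broken.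

Step 6. Ene attack at the allylic positions of the internal alkene and over-oxidation may erode the site selectivity. The fallback sets out from 8 and builds the enal by cleavage and olefination. NBS in aqueous THF at 0 °C should form the bromohydrin of the terminal alkene, (3R,6E)-10-bromo-1-[3-[tert-butyl(dimethyl)silyl]oxy-5-methylphenyl]-3,7,11-trimethyldodec-6-ene-3,11-diol F2. K2CO3 in methanol closes it to the terminal epoxide (3R,6E)-1-[3-[tert-butyl(dimethyl)silyl]oxy-5-methylphenyl]-9-(3,3-dimethyloxiran-2-yl)-3,7-dimethylnon-6-en-3-ol F3. HIO4 in aqueous THF cleaves the epoxide to the shortened aldehyde (4E,8R)-10-[3-[tert-butyl(dimethyl)silyl]oxy-5-methylphenyl]-8-hydroxy-4,8-dimethyldec-4-enal F4. A Wittig reaction with the stabilised ylide Ph3P=C(CH3)CHO in toluene at 90 °C then gives the (E)-enal, which is 10, where the route is rejoined.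

Step 8. The ruthenium carbene may also engage the trisubstituted alkenes, or the terminal double bond may migrate before exchange. The fallback sets out from 10 and replaces steps 7 and 8 by direct prenylation followed by redox correction of the carbinol. Prenylbarium chloride (prenyl chloride, reactive barium from BaI2 and lithium biphenylide, THF, −78 °C) adds through its α-carbon and should give the C12-epimeric alcohols (3R,6E,10E)-1-[3-[tert-butyl(dimethyl)silyl]oxy-5-methylphenyl]-3,7,11,15-tetramethylhexadeca-6,10,14-triene-3,12-diol F5. MnO2 oxidises them to the enone (3R,6E,10E)-1-[3-[tert-butyl(dimethyl)silyl]oxy-5-methylphenyl]-3-hydroxy-3,7,11,15-tetramethylhexadeca-6,10,14-trien-12-one F6. Reduction with BH3·SMe2 and catalytic (S)-2-methyl-CBS-oxazaborolidine, the enone unit acting as the large group, should give the (12R)-alcohol, which is 12, where the route is rejoined.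

Further compounds
F1 | step 10 | 2-[(3R,6E,10E,12R)-3,12-dihydroxy-3,7,11,15-tetramethylhexadeca-6,10,14-trien-1-yl]-6-methylcyclohexa-2,5-diene-1,4-dione | CC(C)=CC[C@@H](O)/C(C)=C/CC/C(C)=C/CC[C@@](CCC1=CC(=O)C=C(C)C1=O)(C)O
F2 | step 6 | (3R,6E)-10-bromo-1-[3-[tert-butyl(dimethyl)silyl]oxy-5-methylphenyl]-3,7,11-trimethyldodec-6-ene-3,11-diol (C10 epimers) | CC(C)(O)C(Br)CC/C(C)=C/CC[C@@](CCc1cc(C)cc(O[Si](C)(C)C(C)(C)C)c1)(C)O
F3 | step 6 | (3R,6E)-1-[3-[tert-butyl(dimethyl)silyl]oxy-5-methylphenyl]-9-(3,3-dimethyloxiran-2-yl)-3,7-dimethylnon-6-en-3-ol (epoxide epimers) | CC1(C)OC1CC/C(C)=C/CC[C@@](CCc1cc(C)cc(O[Si](C)(C)C(C)(C)C)c1)(C)O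
F4 | step 6 | (4E,8R)-10-[3-[tert-butyl(dimethyl)silyl]oxy-5-methylphenyl]-8-hydroxy-4,8-dimethyldec-4-enal | O=CCC/C(C)=C/CC[C@@](CCc1cc(C)cc(O[Si](C)(C)C(C)(C)C)c1)(C)O
F5 | step 8 | (3R,6E,10E)-1-[3-[tert-butyl(dimethyl)silyl]oxy-5-methylphenyl]-3,7,11,15-tetramethylhexadeca-6,10,14-triene-3,12-diol (C12 epimers) | CC(C)=CCC(O)/C(C)=C/CC/C(C)=C/CC[C@@](CCc1cc(C)cc(O[Si](C)(C)C(C)(C)C)c1)(C)O
F6 | step 8 | (3R,6E,10E)-1-[3-[tert-butyl(dimethyl)silyl]oxy-5-methylphenyl]-3-hydroxy-3,7,11,15-tetramethylhexadeca-6,10,14-trien-12-one | CC(C)=CCC(=O)/C(C)=C/CC/C(C)=C/CC[C@@](CCc1cc(C)cc(O[Si](C)(C)C(C)(C)C)c1)(C)O
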